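**Retrosynthetic overview**

1. The target is reached from an N‑Boc cis‑decahydroquinolin‑3‑ol by Mitsunobu esterification with inversion at C3 and a final acidolysis; C8a, C4a and C3 are set one after the other on a bicyclic N‑Boc 8a‑hydroxy‑enone.
2. The strategy rests on the array N1–C2(Me)–C3(O)–C4–C4a–C8a of the piperidine ring. The C3 oxygen with C3, C4, C4a and C8a is a latent furan, and C4a–C8a is the bond shared with the carbocycle, so the precursor is a 2‑(1‑Boc‑aminoethyl)‑4‑alkyl‑4,5,6,7‑tetrahydrobenzofuran.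
3. Key disconnection: N1–C8a, by oxidative ring expansion of that furan (aza‑Achmatowicz) with mCPBA.
4. The precursor comes from 6,7‑dihydrobenzofuran‑4(5H)‑one: enol triflate, B‑alkyl Suzuki coupling with a side chain made from (R)‑1,2‑epoxypentane, iridium‑catalysed asymmetric hydrogenation (C5), furan C2 acetylation and sulfinamide reductive amination (C2).
5. Ring order: carbocycle and furan are present in the starting ketone; the piperidine ring is the only ring formed (step 9).

Key step: step 9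

Remark: the side‑chain alcohol is carried as its tert‑butyl ether, because a silyl ether would not survive the methanolic HCl of step 8; it is cleaved together with the Boc group in step 14.
Assumption: the ligand in step 5 is written as (R); if the first run shows the opposite sense at C4, the antipodal ligand is used.

**Route**

Step 1
Reactants: 1 (R)-1,2-epoxypentane; 2 allylmagnesium bromide
Product: 3 (4R)-oct-7-en-4-ol
Conditions: CuI (10 mol %), THF, −40 → 0 °C; aq. NH4Cl
Reagents that add atoms: none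
Why: Copper‑catalysed SN2 opening of the terminal epoxide at its CH2 carbon by the allyl Grignard reagent leaves the carbinol centre untouched, so the (R)‑epoxide gives the (R)‑alcohol with all eight side‑chain carbons.

Step 2
Reactants: 3 (4R)-oct-7-en-4-ol
Product: 4 (5R)-5-tert-butoxyoct-1-ene
Conditions: Cl3CC(=NH)OtBu, BF3·OEt2 (cat.), cyclohexane/CH2Cl2, rt
Reagents that add atoms: tert-butyl 2,2,2-trichloroacetimidate, CC(C)(C)OC(=N)C(Cl)(Cl)Cl
Why: Acid‑catalysed O‑tert‑butylation with a trichloroacetimidate gives an ether that should withstand organolithium, hydride, peracid and dilute HCl and falls with the Boc group at the end.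

Step 3
Reactants: 5 6,7-dihydrobenzofuran-4(5H)-one
Product: 6 6,7-dihydrobenzofuran-4-yl trifluoromethanesulfonate
Conditions: KN(SiMe3)2, THF, −78 °C; PhNTf2, −78 → 0 °C
Reagents that add atoms: N-phenylbis(trifluoromethanesulfonimide), O=S(=O)(N(c1ccccc1)S(=O)(=O)C(F)(F)F)C(F)(F)F
Why: Enolisation at C5, the only enolisable position, and O‑sulfonylation give the vinyl triflate (enol triflate formation).

Step 4
Reactants: 4 (5R)-5-tert-butoxyoct-1-ene; 6 6,7-dihydrobenzofuran-4-yl trifluoromethanesulfonate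
Product: 8 4-[(5R)-5-tert-butoxyoctyl]-6,7-dihydrobenzofuran, via B-alkyl-9-BBN borane 7 (not isolated)
Conditions: 9-BBN, THF, rt; then 6, PdCl2(dppf) (5 mol %), K3PO4 (aq.), DMF/THF, rt → 50 °C
Reagents that add atoms: none
Why: Anti‑Markovnikov hydroboration of the terminal alkene and B‑alkyl Suzuki–Miyaura coupling with the vinyl triflate join chain and bicycle and place the alkene in the ring (C4=C5), so no E/Z mixture can arise.

Step 5
Reactants: 8 4-[(5R)-5-tert-butoxyoctyl]-6,7-dihydrobenzofuran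
Product: 9 (4R)-4-[(5R)-5-tert-butoxyoctyl]-4,5,6,7-tetrahydrobenzofuran
Conditions: H2 (50 bar), [Ir(cod)((R)-tBu-PHOX)][B(3,5-(CF3)2C6H3)4] (2 mol %), CH2Cl2, rt
Reagents that add atoms: none
Why: Iridium‑catalysed asymmetric hydrogenation of an unfunctionalised trisubstituted cyclic alkene conjugated to an arene (the 1‑alkyl‑3,4‑dihydronaphthalene class) sets C4 under catalyst control, and the disubstituted furan should stay intact.

Step 6
Reactants: 9 (4R)-4-[(5R)-5-tert-butoxyoctyl]-4,5,6,7-tetrahydrobenzofuran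
Product: 10 1-{(4R)-4-[(5R)-5-tert-butoxyoctyl]-4,5,6,7-tetrahydrobenzofuran-2-yl}ethan-1-one
Conditions: n-BuLi, THF, 0 °C; MeC(O)N(OMe)Me, −78 → 0 °C
Reagents that add atoms: N-methoxy-N-methylacetamide, CC(=O)N(C)OC
Why: α‑Lithiation of the furan at its only free α‑position (C2) and acylation with a Weinreb amide, whose chelated adduct prevents over‑addition.

Step 7
Reactants: 10 1-{(4R)-4-[(5R)-5-tert-butoxyoctyl]-4,5,6,7-tetrahydrobenzofuran-2-yl}ethan-1-one; 11 (R)-2-methylpropane-2-sulfinamide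
Product: 13 (R)-N-[(1R)-1-{(4R)-4-[(5R)-5-tert-butoxyoctyl]-4,5,6,7-tetrahydrobenzofuran-2-yl}ethyl]-2-methylpropane-2-sulfinamide, via N-sulfinyl ketimine 12 (not isolated)
Conditions: Ti(OEt)4, THF, 65 °C; then NaBH4, −48 °C
Reagents that add atoms: none
Why: Sulfinamide reductive amination: Ti(OEt)4‑mediated condensation gives the (E)‑ketimine, and NaBH4 reduces it through the chelated cyclic transition state, which for an (R)‑sulfinyl aryl methyl ketimine should give the (R)‑carbinamine centre.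

Step 8
Reactants: 13 (R)-N-[(1R)-1-{(4R)-4-[(5R)-5-tert-butoxyoctyl]-4,5,6,7-tetrahydrobenzofuran-2-yl}ethyl]-2-methylpropane-2-sulfinamide
Product: 15 tert-butyl N-[(1R)-1-{(4R)-4-[(5R)-5-tert-butoxyoctyl]-4,5,6,7-tetrahydrobenzofuran-2-yl}ethyl]carbamate, via ammonium chloride 14 (not isolated)
Conditions: HCl (4 M in dioxane), MeOH, 0 °C; evaporate; Boc2O, Et3N, CH2Cl2, rt
Reagents that add atoms: di-tert-butyl dicarbonate, CC(C)(C)OC(=O)OC(=O)OC(C)(C)C
Why: Acidolysis of the S–N bond (sulfinyl transfer to methanol) and N‑acylation with Boc2O; the tert‑butyl ether should survive the brief cold methanolic HCl and the stereocentres are not involved.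

Step 9
Reactants: 15 tert-butyl N-[(1R)-1-{(4R)-4-[(5R)-5-tert-butoxyoctyl]-4,5,6,7-tetrahydrobenzofuran-2-yl}ethyl]carbamate
Product: 17 tert-butyl (2R,5R)-5-[(5R)-5-tert-butoxyoctyl]-8a-hydroxy-2-methyl-3-oxo-3,5,6,7,8,8a-hexahydroquinoline-1(2H)-carboxylate (8a-epimers), via (Z)-ene-dione 16 (not isolated)
Conditions: mCPBA (1.2 equiv), CH2Cl2, 0 °C → rt
Reagents that add atoms: 3-chloroperbenzoic acid, O=C(OO)c1cccc(Cl)c1
Why: The peracid transfers oxygen to the electron‑rich furan, which opens to the (Z)‑ene‑dione 16, where the former furan oxygen is the C3 ketone and C8a is a ring ketone; this is the aza‑Achmatowicz rearrangement of an N‑acyl furfurylamine, known also for furans with a carbon substituent at the second α‑position. The carbamate N–H then adds to the C8a carbonyl in a 6‑exo‑trig hemiaminal closure that forms N1–C8a and the six‑membered aza‑enone ring, the Z geometry inherited from the furan keeping nitrogen and C8a within reach. Because the cyclohexane is already fused to the furan through C4a–C8a, this one closure gives the whole bicyclic skeleton with the C2 methyl group, the C3 oxygen and the C5 chain in place. The only new stereocentre is the hemiaminal carbon C8a, which is set by ring–chain equilibration and need not be controlled since it becomes planar again in step 10; C2 and C5 are not touched. The selectivity needed is chemoselectivity for the furan, secured by the absence of any other electron‑rich π‑system or oxidisable heteroatom and by using little more than one equivalent of peracid at 0 °C, so that the electron‑poor ene‑dione should not be oxidised further.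

Step 10
Reactants: 17 tert-butyl (2R,5R)-5-[(5R)-5-tert-butoxyoctyl]-8a-hydroxy-2-methyl-3-oxo-3,5,6,7,8,8a-hexahydroquinoline-1(2H)-carboxylate (8a-epimers)
Product: 19 tert-butyl (2R,5R,8aS)-5-[(5R)-5-tert-butoxyoctyl]-2-methyl-3-oxo-3,5,6,7,8,8a-hexahydroquinoline-1(2H)-carboxylate, via N-acyliminium ion 18 (not isolated)
Conditions: Et3SiH, BF3·OEt2, CH2Cl2, −78 → −40 °C
Reagents that add atoms: none
Why: Ionic reduction of an N‑acyl hemiaminal: BF3·OEt2 ionises both epimers (and closes any open‑chain 16) to the planar N‑acyliminium ion, and the silane should add to C8a on the face opposite the C2 methyl group, held pseudoaxial by A(1,3) strain with the Boc group, and opposite the C5 chain, which lets C8 swing pseudoaxial beside the methyl group and gives the 2,8a‑cis (8aS) product.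

Step 11
Reactants: 19 tert-butyl (2R,5R,8aS)-5-[(5R)-5-tert-butoxyoctyl]-2-methyl-3-oxo-3,5,6,7,8,8a-hexahydroquinoline-1(2H)-carboxylate
Product: 20 tert-butyl (2R,4aR,5R,8aS)-5-[(5R)-5-tert-butoxyoctyl]-2-methyl-3-oxooctahydroquinoline-1(2H)-carboxylate
Conditions: H2 (1 atm), Pd/C, EtOAc, rt
Reagents that add atoms: none
Why: Heterogeneous hydrogenation of the enone C4=C4a: with the C2 methyl group and C8 both pseudoaxial on the carbamate, the carbocycle is folded under one face, so hydrogen should add to the open face syn to H‑8a and give the cis ring fusion (4aR) with H‑4a cis to H‑5.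

Step 12
Reactants: 20 tert-butyl (2R,4aR,5R,8aS)-5-[(5R)-5-tert-butoxyoctyl]-2-methyl-3-oxooctahydroquinoline-1(2H)-carboxylate
Product: 21 tert-butyl (2R,3R,4aR,5R,8aS)-5-[(5R)-5-tert-butoxyoctyl]-3-hydroxy-2-methyloctahydroquinoline-1(2H)-carboxylate
Conditions: LiBH(s-Bu)3, THF, −78 °C
Reagents that add atoms: none
Why: Ketone reduction with a bulky hydride, which should approach C3 from the convex face opposite the axial C2 methyl group and give the alcohol cis to that methyl group (3R).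

Step 13
Reactants: 21 tert-butyl (2R,3R,4aR,5R,8aS)-5-[(5R)-5-tert-butoxyoctyl]-3-hydroxy-2-methyloctahydroquinoline-1(2H)-carboxylate; 22 (E)-oct-2-enoic acid
Product: 23 tert-butyl (2R,3S,4aR,5R,8aS)-5-[(5R)-5-tert-butoxyoctyl]-2-methyl-3-{[(2E)-oct-2-enoyl]oxy}octahydroquinoline-1(2H)-carboxylate
Conditions: PPh3, DIAD, THF, 0 °C → rt
Reagents that add atoms: none
Why: Mitsunobu esterification: the carboxylate displaces the phosphine‑activated equatorial C3 oxygen by SN2 with inversion, which installs the ester trans to the C2 methyl group (3S); an equatorial leaving group has no anti‑periplanar hydrogen for elimination.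

Step 14
Reactants: 23 tert-butyl (2R,3S,4aR,5R,8aS)-5-[(5R)-5-tert-butoxyoctyl]-2-methyl-3-{[(2E)-oct-2-enoyl]oxy}octahydroquinoline-1(2H)-carboxylate
Product: 24 (2R,3S,4aR,5R,8aS)-5-[(5R)-5-hydroxyoctyl]-2-methyldecahydroquinolin-3-yl (2E)-oct-2-enoate
Conditions: TFA/CH2Cl2 (1:1), 0 °C → rt; aq. NaHCO3
Reagents that add atoms: none
Why: Acidolysis of both tert‑butyl groups (Boc carbamate and tert‑butyl ether) through the tert‑butyl cation; the amine stays protonated until work‑up, so the enoate and all stereocentres should be untouched.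

**Compound list**

1 | (R)-1,2-epoxypentane | CCC[C@@H]1CO1 | starting material
2 | allylmagnesium bromide | C=CC[Mg]Br | starting material
3 | (4R)-oct-7-en-4-ol | C=CCC[C@H](O)CCC | intermediate
4 | (5R)-5-tert-butoxyoct-1-ene | C=CCC[C@H](OC(C)(C)C)CCC | intermediate
5 | 6,7-dihydrobenzofuran-4(5H)-one | O=C1CCCc2occc21 | starting material
6 | 6,7-dihydrobenzofuran-4-yl trifluoromethanesulfonate | O=S(=O)(OC1=CCCc2occc21)C(F)(F)F | intermediate
7 | 9-[(5R)-5-tert-butoxyoctyl]-9-borabicyclo[3.3.1]nonane (not isolated) | B1(CCCC[C@H](OC(C)(C)C)CCC)C2CCCC1CCC2 | intermediate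
8 | 4-[(5R)-5-tert-butoxyoctyl]-6,7-dihydrobenzofuran | C1(CCCC[C@H](OC(C)(C)C)CCC)=CCCc2occc21 | intermediate
9 | (4R)-4-[(5R)-5-tert-butoxyoctyl]-4,5,6,7-tetrahydrobenzofuran | c1cc2c(o1)CCC[C@H]2CCCC[C@H](OC(C)(C)C)CCC | intermediate
10 | 1-{(4R)-4-[(5R)-5-tert-butoxyoctyl]-4,5,6,7-tetrahydrobenzofuran-2-yl}ethan-1-one | CC(=O)c1cc2c(o1)CCC[C@H]2CCCC[C@H](OC(C)(C)C)CCC | intermediate
11 | (R)-2-methylpropane-2-sulfinamide | CC(C)(C)[S@@](=O)N | starting material
12 | (R,E)-N-sulfinyl ketimine of 10 (not isolated) | C/C(=N\[S@](=O)C(C)(C)C)c1cc2c(o1)CCC[C@H]2CCCC[C@H](OC(C)(C)C)CCC | intermediate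
13 | (R)-N-[(1R)-1-{(4R)-4-[(5R)-5-tert-butoxyoctyl]-4,5,6,7-tetrahydrobenzofuran-2-yl}ethyl]-2-methylpropane-2-sulfinamide | C[C@@H](N[S@](=O)C(C)(C)C)c1cc2c(o1)CCC[C@H]2CCCC[C@H](OC(C)(C)C)CCC | intermediate
14 | (1R)-1-{(4R)-4-[(5R)-5-tert-butoxyoctyl]-4,5,6,7-tetrahydrobenzofuran-2-yl}ethan-1-aminium chloride (not isolated) | C[C@@H]([NH3+])c1cc2c(o1)CCC[C@H]2CCCC[C@H](OC(C)(C)C)CCC.[Cl-] | intermediate
15 | tert-butyl N-[(1R)-1-{(4R)-4-[(5R)-5-tert-butoxyoctyl]-4,5,6,7-tetrahydrobenzofuran-2-yl}ethyl]carbamate | C[C@@H](NC(=O)OC(C)(C)C)c1cc2c(o1)CCC[C@H]2CCCC[C@H](OC(C)(C)C)CCC | intermediate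
16 | tert-butyl N-[(2R,4Z)-4-{(2R)-2-[(5R)-5-tert-butoxyoctyl]-6-oxocyclohexylidene}-3-oxobutan-2-yl]carbamate (not isolated) | C[C@@H](NC(=O)OC(C)(C)C)C(=O)/C=C1\C(=O)CCC[C@H]1CCCC[C@H](OC(C)(C)C)CCC | intermediate
17 | tert-butyl (2R,5R)-5-[(5R)-5-tert-butoxyoctyl]-8a-hydroxy-2-methyl-3-oxo-3,5,6,7,8,8a-hexahydroquinoline-1(2H)-carboxylate (8a-epimers) | C[C@H]1N(C(=O)OC(C)(C)C)C2(O)CCC[C@@H](CCCC[C@H](OC(C)(C)C)CCC)C2=CC1=O | intermediate
18 | (2R,5R)-1-(tert-butoxycarbonyl)-5-[(5R)-5-tert-butoxyoctyl]-2-methyl-3-oxo-2,3,5,6,7,8-hexahydroquinolin-1-ium hydroxytrifluoroborate (not isolated) | C[C@H]1[N+](C(=O)OC(C)(C)C)=C2CCC[C@@H](CCCC[C@H](OC(C)(C)C)CCC)C2=CC1=O.O[B-](F)(F)F | intermediate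
19 | tert-butyl (2R,5R,8aS)-5-[(5R)-5-tert-butoxyoctyl]-2-methyl-3-oxo-3,5,6,7,8,8a-hexahydroquinoline-1(2H)-carboxylate | O=C1C=C2[C@H](CCCC[C@H](OC(C)(C)C)CCC)CCC[C@@H]2N(C(=O)OC(C)(C)C)[C@@H]1C | intermediate
20 | tert-butyl (2R,4aR,5R,8aS)-5-[(5R)-5-tert-butoxyoctyl]-2-methyl-3-oxooctahydroquinoline-1(2H)-carboxylate | O=C1C[C@@H]2[C@H](CCCC[C@H](OC(C)(C)C)CCC)CCC[C@@H]2N(C(=O)OC(C)(C)C)[C@@H]1C | intermediate
21 | tert-butyl (2R,3R,4aR,5R,8aS)-5-[(5R)-5-tert-butoxyoctyl]-3-hydroxy-2-methyloctahydroquinoline-1(2H)-carboxylate | O[C@@H]1C[C@@H]2[C@H](CCCC[C@H](OC(C)(C)C)CCC)CCC[C@@H]2N(C(=O)OC(C)(C)C)[C@@H]1C | intermediate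
22 | (E)-oct-2-enoic acid | CCCCC/C=C/C(=O)O | starting material
23 | tert-butyl (2R,3S,4aR,5R,8aS)-5-[(5R)-5-tert-butoxyoctyl]-2-methyl-3-{[(2E)-oct-2-enoyl]oxy}octahydroquinoline-1(2H)-carboxylate | CCCCC/C=C/C(=O)O[C@H]1C[C@@H]2[C@H](CCCC[C@H](OC(C)(C)C)CCC)CCC[C@@H]2N(C(=O)OC(C)(C)C)[C@@H]1C | intermediate
24 | (2R,3S,4aR,5R,8aS)-5-[(5R)-5-hydroxyoctyl]-2-methyldecahydroquinolin-3-yl (2E)-oct-2-enoate | CCCCC/C=C/C(=O)O[C@H]1C[C@@H]2[C@H](CCCC[C@H](O)CCC)CCC[C@@H]2N[C@@H]1C | target

**Step count**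

Total: 14 steps. Longest linear sequence: 13 steps (steps 1, 2, 4–14 from (R)-1,2-epoxypentane; step 3 is the one‑step side branch).

**Steps most likely to fail**

Step 9. The weakly nucleophilic carbamate may close only slowly onto the hindered ring ketone, so that the ene‑dione isomerises to its E form or is oxidised further before it is captured. The fallback changes the nitrogen group to a sulfonamide, whose more acidic N–H closes readily and gives stable N‑sulfonyl hemiaminals. It sets out from ammonium chloride 14, which with 2‑(trimethylsilyl)ethanesulfonyl chloride and Et3N gives N-[(1R)-1-{(4R)-4-[(5R)-5-tert-butoxyoctyl]-4,5,6,7-tetrahydrobenzofuran-2-yl}ethyl]-2-(trimethylsilyl)ethanesulfonamide F1. Oxidation with mCPBA would give the N‑sulfonyl 8a‑hydroxy‑enone F2; Et3SiH/BF3·OEt2 the N‑sulfonyl enone F3; H2 with Pd/C the cis‑fused N‑sulfonyl ketone F4; and LiBH(s-Bu)3 the N‑sulfonyl cis‑alcohol F5. CsF in DMF at 95 °C then removes the sulfonyl group to give the amino alcohol F6, and Boc2O returns to the route at compound 21.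

Step 10. Hydride transfer to the hindered, fully substituted iminium carbon may be slower than proton loss from C8 or C2 (enamide formation or aromatisation to a hydroxypyridine), or the facial selectivity may be poor. The fallback sets C8a and C4a together by catalytic syn addition of hydrogen instead of ionic hydride delivery. It sets out from 17: H2 with Pd/C saturates C4=C4a to the saturated keto‑hemiaminal F7, which can no longer aromatise. Catalytic pyridinium p‑toluenesulfonate in toluene at 60 °C over molecular sieves dehydrates it to the ring‑fusion enecarbamate tert-butyl (2R,5R)-5-[(5R)-5-tert-butoxyoctyl]-2-methyl-3-oxo-3,4,5,6,7,8-hexahydroquinoline-1(2H)-carboxylate F8. Hydrogenation of F8 (H2, 50 bar, Pd(OH)2/C, EtOAc) should add both hydrogens to the face opposite the pseudoaxial C2 methyl group and the pseudoaxial C5 chain, and returns to the route at compound 20.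

Step 5. Enantioface discrimination may be insufficient on this furan‑fused alkene, or the acidic iridium hydride may decompose the vinylfuran. The fallback builds the C4 centre by asymmetric conjugate addition and forms the furan afterwards. It sets out from alkene 4: hydroboration with Et2BH gives diethyl[(5R)-5-tert-butoxyoctyl]borane F9, and boron–zinc exchange with Et2Zn gives bis[(5R)-5-tert-butoxyoctyl]zinc F10. Conjugate addition of F10 to cyclohex‑2‑en‑1‑one with Cu(OTf)2 and a binaphthol‑derived phosphoramidite (the ligand hand that gives the 3R ketone), with the zinc enolate trapped in the same flask by allyl acetate and Pd(PPh3)4, would give (2S,3R)-2-allyl-3-[(5R)-5-tert-butoxyoctyl]cyclohexan-1-one F11. Ozonolysis (O3, then PPh3) gives the keto aldehyde F12, and Paal–Knorr cyclodehydration with catalytic pyridinium p‑toluenesulfonate returns to the route at compound 9.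

Further compounds
F1 | step 9 | N-[(1R)-1-{(4R)-4-[(5R)-5-tert-butoxyoctyl]-4,5,6,7-tetrahydrobenzofuran-2-yl}ethyl]-2-(trimethylsilyl)ethanesulfonamide | C[C@@H](NS(=O)(=O)CC[Si](C)(C)C)c1cc2c(o1)CCC[C@H]2CCCC[C@H](OC(C)(C)C)CCC
F2 | step 9 | (2R,5R)-5-[(5R)-5-tert-butoxyoctyl]-8a-hydroxy-2-methyl-1-{[2-(trimethylsilyl)ethyl]sulfonyl}-1,5,6,7,8,8a-hexahydroquinolin-3(2H)-one (8a-epimers) | C[C@H]1N(S(=O)(=O)CC[Si](C)(C)C)C2(O)CCC[C@@H](CCCC[C@H](OC(C)(C)C)CCC)C2=CC1=O
F3 | step 9 | (2R,5R,8aS)-5-[(5R)-5-tert-butoxyoctyl]-2-methyl-1-{[2-(trimethylsilyl)ethyl]sulfonyl}-1,5,6,7,8,8a-hexahydroquinolin-3(2H)-one | O=C1C=C2[C@H](CCCC[C@H](OC(C)(C)C)CCC)CCC[C@@H]2N(S(=O)(=O)CC[Si](C)(C)C)[C@@H]1C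
F4 | step 9 | (2R,4aR,5R,8aS)-5-[(5R)-5-tert-butoxyoctyl]-2-methyl-1-{[2-(trimethylsilyl)ethyl]sulfonyl}octahydroquinolin-3(2H)-one | O=C1C[C@@H]2[C@H](CCCC[C@H](OC(C)(C)C)CCC)CCC[C@@H]2N(S(=O)(=O)CC[Si](C)(C)C)[C@@H]1C
F5 | step 9 | (2R,3R,4aR,5R,8aS)-5-[(5R)-5-tert-butoxyoctyl]-2-methyl-1-{[2-(trimethylsilyl)ethyl]sulfonyl}decahydroquinolin-3-ol | O[C@@H]1C[C@@H]2[C@H](CCCC[C@H](OC(C)(C)C)CCC)CCC[C@@H]2N(S(=O)(=O)CC[Si](C)(C)C)[C@@H]1C
F6 | step 9 | (2R,3R,4aR,5R,8aS)-5-[(5R)-5-tert-butoxyoctyl]-2-methyldecahydroquinolin-3-ol | O[C@@H]1C[C@@H]2[C@H](CCCC[C@H](OC(C)(C)C)CCC)CCC[C@@H]2N[C@@H]1C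
F7 | step 10 | tert-butyl (2R,5R)-5-[(5R)-5-tert-butoxyoctyl]-8a-hydroxy-2-methyl-3-oxooctahydroquinoline-1(2H)-carboxylate (4a,8a-isomers) | C[C@H]1N(C(=O)OC(C)(C)C)C2(O)CCC[C@@H](CCCC[C@H](OC(C)(C)C)CCC)C2CC1=O
F8 | step 10 | tert-butyl (2R,5R)-5-[(5R)-5-tert-butoxyoctyl]-2-methyl-3-oxo-3,4,5,6,7,8-hexahydroquinoline-1(2H)-carboxylate | C[C@H]1N(C(=O)OC(C)(C)C)C2=C(CC1=O)[C@H](CCCC[C@H](OC(C)(C)C)CCC)CCC2
F9 | step 5 | diethyl[(5R)-5-tert-butoxyoctyl]borane | CCB(CC)CCCC[C@H](OC(C)(C)C)CCC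
F10 | step 5 | bis[(5R)-5-tert-butoxyoctyl]zinc | [Zn](CCCC[C@H](OC(C)(C)C)CCC)CCCC[C@H](OC(C)(C)C)CCC
F11 | step 5 | (2S,3R)-2-allyl-3-[(5R)-5-tert-butoxyoctyl]cyclohexan-1-one | O=C1CCC[C@@H](CCCC[C@H](OC(C)(C)C)CCC)[C@@H]1CC=C
F12 | step 5 | 2-{(1S,2R)-2-[(5R)-5-tert-butoxyoctyl]-6-oxocyclohexyl}acetaldehyde | O=C1CCC[C@@H](CCCC[C@H](OC(C)(C)C)CCC)[C@@H]1CC=O
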